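E and Z cannot be the whole of the dawn flask: at its last reading they sum to 52.4% of the charge, and within the scatter neither is still rising. Something else holds the remainder, either L left over or an unseen G.

| flask | L | J | X | Q | temperature | remark | time |
|---|---|---|---|---|---|---|---|
| noon | 0.56 M | 0.10 M | 0.20 M | 4 mM | 20 °C | run made earlier |  |
| dawn | 0.88 M | 0.10 M | 0.20 M | 4 mM | 70 °C | run made earlier |  |
| spring | 0.40 M | 0.20 M | 0.20 M | 4 mM | 20 °C | run made earlier |  |
| oak | 0.40 M | 0.100 M | 0.200 M | 4.0 mM | 25 °C |  | 6.0 min |
| alder | 0.40 M | 0.100 M | 0.200 M | 4.0 mM | 85 °C |  | 6.0 min |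
| elm | 0.40 M | 0.100 M | 0.200 M | 4.0 mM | 115 °C |  | 6.0 min |
| maple | 0.40 M | 0.100 M | 0.200 M | 4.0 mM | 55 °C |  | 6.0 min |

noon run (percent of the L and J together charged)

| time / min | E / % | Z / % |
|---|---|---|
| 0.200 | 6.3 | 17.1 |
| 0.500 | 13.7 | 19.5 |
| 1.00 | 25.5 | 22.7 |
| 1.50 | 34.8 | 25.7 |
| 2.00 | 37.3 | 27.7 |
| 3.00 | 48.1 | 32.5 |
| 4.00 | 51.4 | 31.7 |

dawn run (percent of the L and J together charged)

| time / s | E / % | Z / % |
|---|---|---|
| 10.0 | 11.0 | 40.4 |
| 15.0 | 12.5 | 42.2 |
| 25.0 | 13.0 | 39.4 |

spring run (percent of the L and J together charged)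

| time / min | E / % | Z / % |
|---|---|---|
| 0.333 | 7.4 | 35.3 |
| 0.833 | 18.6 | 39.8 |
| 1.50 | 28.3 | 42.0 |
| 2.50 | 33.8 | 45.6 |
| 4.00 | 41.8 | 47.8 |

(each reading ± 1 percentage point)

- the numbers in the tables scatter with a standard deviation of 1 percentage point
- in a conversion J counts as not yet reacted

- the best flask by share of E in all that became E or Z or G; "all alike" if 1.5 percentage points covers them all (oak / alder / elm / maple / all alike)
- share of E in all that became E or Z or G, oak
- share of E in all that became E or Z or G, alder
- share of E in all that became E or Z or G, elm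
- share of E in all that became E or Z or G, maple

We bracket oak with two extreme flasks. In noon, Z stands at 17.1% by the first reading, where J's part of the charge is 15.2%, so we book J to Z. If every L then went to E, the share of E in oak would be L's part, 80.0%; if no L went there, it would be nil. Between these the flask sits by its split: the rate of L into E divided by the rate of L into anything else, a selectivity factor. For L used up, J booked to Z and both routes first order in L, the share is L's part times split/(1+split).

Noon's E at 1.50 min and 3.00 min stands in the ratio 1.38. A first-order rise then gives a rate constant of 0.641 min⁻¹ and a final E of 56.3%, so noon's split reads 1.97. Noon's constant, read at 20 °C, would leave 2.14% of L after 6.0 min, and oak is warmer, so we take L in oak as used up. We take dawn as finished, its remainder being G, which gives a split of 0.169. Running the logarithm of the split straight in temperature, oak's split, its rate of L into E over its rate of L elsewhere, is 1.54. Our shares are then 48.6% for oak and 20.9% for maple. Extrapolating past dawn gives 5.99% for alder and 1.46% for elm, so oak ranks highest.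

The forecast read dawn differently, “the catalyst dies quickly when hot”. It named oak best, with 55% for oak, 12% for alder, 5% for elm and 30% for maple.

The flasks give oak as best, with 48.8% for oak, 5.36% for alder, 1.53% for elm and 18.9% for maple.

    Q + J → Q + Z (k = 50700 M⁻¹ min⁻¹, Ea = 43.0 kJ mol⁻¹)
    L → G (k = 0.113 min⁻¹, Ea = 96.0 kJ mol⁻¹)
    J + X → D (k = 2.83 M⁻¹ min⁻¹, Ea = 65.0 kJ mol⁻¹)
    L + Q → Q + E (k = 131 M⁻¹ min⁻¹, Ea = 40.0 kJ mol⁻¹)
    L ⇌ J (K = 0.439, k = 0.223 min⁻¹, Ea = 75.0 kJ mol⁻¹, ΔH = 26.0 kJ mol⁻¹)
    (constants at 25 °C)

In oak, L enters E at 0.524 min⁻¹ and leaves towards G and J together at 0.336 min⁻¹, which is slower. That is a split of 1.56 against the carried 1.54, and at the asked time oak holds G at 10.5% with Q at 100%.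

For a neighbour of oak charged with 0.010 M of Q, the split scales with [Q] to 3.86, which gives a share of 63.5%. The computed flask gives 63.7%.

The earlier runs and the new flask were generated by integration on assumed constants; the scatter is artificial.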